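(All runs are calculated with constants of no real substance, and the scatter is random.)

The first question is an easy one: of the E (substrate) a run has lost, how much has come out as L (product)? Z and X are catalysts. The suspected route is that Z turns E into J and back, J binds X to form D, Q turns D into L and frees X, and X also decays to G.

| flask | E | Q | Z | X | remark | time |
|---|---|---|---|---|---|---|
| north | 0.14 M | 0.252 M | 1.7 mM | 0.12 mM | the very flask that is asked about, followed so far |  |
| west | 0.14 M | 0.17 M | 1.7 mM | 0.12 mM | run made earlier |  |
| flask | 0.14 M | 0.252 M | 1.7 mM | 0.12 mM |  | 10 min |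

north run (percent of the E charged)

| time / s | L / % | E / % |
|---|---|---|
| 30.0 | 1 | 96 |
| 60.0 | 0 | 96 |
| 90.0 | 0 | 91 |
| 120 | 0 | 86 |

west run (percent of the E charged)

| time / min | L / % | E / % |
|---|---|---|
| 2.50 | 3 | 87 |
| 5.00 | 1 | 76 |
| 8.00 | 10 | 62 |
| 10.0 | 11 | 60 |

(scatter of a reading: 1.5 percentage points)

- how much L the flask holds at 10 min, in percent of the E charged
- how much E the flask holds at 10 min, in percent of the E charged
- how much J the flask holds at 10 min, in percent of the E charged
- concentration of Q at 10 min, in M

- on the list of suspects stand: E + Z <-> Z + J; X + J <-> D; Q + D -> X + L; X -> G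

Asked: What do you read from the west run?

Answer: At 10.0 min it holds 11% L and has lost 40.0% of its E. Dividing gives 0.275, the share s: L gained per E lost, read at one moment. Time stays in this share, so I hold it against another flask read at the same moment.

Asked: How firm is that?

Answer: Not very. The scatter is 13.6% of that L reading, so s carries about that uncertainty.

Asked: The north flask has more Q. What then?

Answer: Its Q charge is 1.48 times the west charge. On the suspect list, Q enters at D and not in the step of E with Z. I therefore keep the west loss of E and scale s to 0.408.

Asked: Doesn't that assume the same D in both flasks?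

Answer: Yes, and that is the weak spot, so I treat my figure as the high side. I commit to L 16.3%, E 60%, J 23.7% and Q 0.229 M. E is the limiting reagent, with less charged than Q.

The forecast gives L 15%, E 59%, J 26% and Q 0.231 M. Its L is lower than mine, and it says: “Partial saturation of the binding step, or catalyst death, could reduce this”.

At 10 min the flask gives L 14.1%, E 56.7%, J 29.2% and Q 0.232 M. The forecast stands within its margins.

    E + Z ⇌ Z + J (K = 2.39, k = 37.5 M⁻¹ min⁻¹)
    X + J ⇌ D (K = 1620 M⁻¹, k = 4130 M⁻¹ min⁻¹)
    Q + D → X + L (k = 103 M⁻¹ min⁻¹)
    X → G (k = 0.0630 min⁻¹)

The flask's share at 10 min is 0.324, beside the 0.275 read in the west run. At that time the flask still holds 56.7% as E and 29.2% as J, and it has not come to rest. Left until 100 min, it holds L 87.2%, E 5.10%, J 7.70% and Q 0.130 M, and G has grown to 64.0% of the X charged. The flask's share has then climbed to 0.919, so a value of s belongs to the moment it was read.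

A neighbour flask is charged with 4.8 × 10⁻⁵ M of X, 0.400 of this flask's charge. Taking s in step with X gives 0.130, and with the same E loss, L 5.63%. Computed at 10 min, that neighbour holds L 5.96% and E 57.5%.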